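At early times the first end groups fall at nearly one pace in both earlier runs, 0.200 h⁻¹ in epsilon and 0.212 h⁻¹ in delta, although delta is charged 2.81 times as concentrated. The main exit therefore looks pseudo-first-order, and links are a minor branch beside it.

| flask | first end groups | second end groups | remark | time |
|---|---|---|---|---|
| epsilon | 0.0096 M | 1.02 equiv | run made earlier |  |
| delta | 0.027 M | 1.02 equiv | run made earlier |  |
| noon | 0.033 M | 1.02 equiv |  | 40 h |
| midnight | 0.015 M | 1.02 equiv |  | 40 h |

- epsilon (time / h: links / %, first end groups / %): 3.00: 2.8, 54.9; 6.00: 4.8, 30.6; 12.0: 5.2, 10.1; 20.0: 4.9, 1.8; 40.0: 4.8, 0.7
- delta (time / h: links / %, first end groups / %): 8.00: 11.1, 18.3; 15.0: 11.5, 4.1; 25.0: 11.1, 0.3; 30.0: 11.4, 0; 40.0: 11.5, 0.5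

(standard deviation of a reading: 0.5 percentage points)

- where the amount of first end groups changes, what is given in equivalents or mol% on it follows

- the flask that ends with the higher amount of links, in percent of the first end groups charged, or "neither" when 2 percentage points or less lies between them (noon / midnight / neither)
- final links, as a percentage of the first end groups charged, in noon
- final links, as a percentage of the first end groups charged, in midnight

Dividing the rate of link making by the total rate of loss removes time. If links form in proportion to c(first end groups) × c(second end groups), and the other exit in proportion to c(first end groups), each first end group lost becomes a link with the share c(second end groups)/(c(second end groups) + K). At 1.02 equiv, c(second end groups) falls from about the charge towards zero, so the midpoint, half the charge, should give a fair average share. The delta plateau of 11.4% then gives 0.105 M, the crossover concentration at which both exits run equally fast.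

One objection is the excess of second end groups, but in noon it is 6.60 × 10⁻⁴ M, which is less than K and can be ignored. A second is that links might be consumed later, and the epsilon tail cannot dismiss it: the move from 5.2% to 4.8% lies within the scatter of 0.5 percentage points, but at 12.0 h epsilon holds just 10.1% of its first end groups, so this objection stays open and my reckoning does not compute it. A third objection also stands: the epsilon plateau of 4.97% gives a lower K, 0.0918 M. Delta's larger reading at the same scatter is the sharper, so my reckoning keeps its K: 13.6% for noon and 6.66% for midnight, or 7.55% for midnight with epsilon's K. Either way the gap exceeds 2 points.

The forecast, by a different formula, says noon, with 13% for noon and 7.2% for midnight, on the ground that “The plateau yield rises with concentration”.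

The simulation gives noon: 13.1% in noon and 7.08% in midnight.

    first end groups + second end groups → links (k = 5.60 × 10⁻⁴ M⁻¹ s⁻¹)
    first end groups + second end groups → rings, rate k2*[first end groups] as long as [second end groups] is above zero (k = 5.20 × 10⁻⁵ s⁻¹)
    first end groups + links → side product (k = 3.90 × 10⁻⁴ M⁻¹ s⁻¹)

The gap comes from the charge concentration: midnight brought to noon's concentration ends at 13.1% instead of 7.08%. In noon the midpoint of 0.0165 M lies below K, so rings hold 83.1% at 40.0 h. A neighbouring flask, noon with 4.10 equiv of second end groups, has a midpoint c(second end groups) of 0.119 M, above K, and so K gives a link share of 53.1%. The computed flask ends at 51.6%.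

(The readings are simulated with made-up constants; scatter was added.)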